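A slow feed invites a pitfall: writing off the whole feed time, as if the flask stood idle until the last drop.

| setting | Wednesday's | Monday's | Saturday's | east | north-east | north-west | north |
|---|---|---|---|---|---|---|---|
| starting material | 26 mM | 17 mM | 39 mM | 26 mM | 26 mM | 26 mM | 26 mM |
| second substrate | 26 mM | 26 mM | 26 mM | 26.0 mM (fed, over 1.0 min) | 26.0 mM | 26.0 mM | 26.0 mM (fed, over 10 min) |
| reagent | 20.8 mM | 20.8 mM | 20.8 mM | 20.8 mM | 20.8 mM | 20.8 mM (fed, over 10 min) | 20.8 mM |
| free catalyst | 52 µM | 52 µM | 52 µM | 52 µM | 52 µM | 52 µM | 52 µM |
| remark | run made earlier | run made earlier | run made earlier | all else is in the flask from the start; the feed brings no volume worth counting | everything together at the start | all else is in the flask from the start; the feed brings no volume worth counting | all else is in the flask from the start; the feed brings no volume worth counting |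
| time |  |  |  | 15 min | 15 min | 15 min | 15 min |

- Wednesday's (time / min: target / %, starting material / %): 0.667: 1.5, 99.2; 2.00: 3.5, 96.1; 3.00: 4.2, 95.2; 5.00: 7.8, 90.7; 6.00: 8.4, 92.0; 10.0: 14.7, 88.6
- Monday's (time / min: target / %, starting material / %): 2.50: 3.8, 94.5; 5.00: 8.8, 90.6; 8.00: 12.2, 86.1; 10.0: 15.2, 85.9; 12.0: 16.5, 82.5; 15.0: 20.0, 80.2
- Saturday's (time / min: target / %, starting material / %): 2.50: 6.0, 95.4; 5.00: 8.7, 92.6; 8.00: 11.6, 89.2; 10.0: 11.3, 87.5; 12.0: 13.6, 86.0; 15.0: 17.3, 83.2

(each reading ± 1 percentage point)

- what was read earlier has a scatter of 1 percentage point, one standard deviation
- a reading or a percentage of target counts all its forms, free or not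

1. the best flask by amount of target, in percent of the starting material charged; "all alike" if 1.5 percentage points covers them all (east / north-east / north-west / north / all alike)
2. amount of target at the end, in percent of the starting material charged, east
3. amount of target at the end, in percent of the starting material charged, north-east
4. amount of target at the end, in percent of the starting material charged, north-west
5. amount of target at the end, in percent of the starting material charged, north

Monday's, Wednesday's and Saturday's runs differ in starting material but all start with c(reagent) at 20.8 mM, so they offer no comparison of different starting c(reagent). In our own reckoning we assume first order, meaning the rate of target moves in step with c(reagent). Reagent is the limiting reagent here, at 0.800 equivalents to starting material.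

In north-west, the reagent delivered during a steady feed averages half of the charge, before any is used. On our assumption of first order, half the feed time counts as lost, and north-west has 10.0 min out of 15 min. We call this the full-charge time, the time less half of the feed time.

Wednesday's run had north-west's charges with all the reagent in from the start, and it read 14.7% of target at 10.0 min. That time matches the full-charge time, so this reading, with its scatter of 1 percentage point, is our estimate for north-west. East and north feed the second substrate instead. The runs all start with c(second substrate) at 26.0 mM, so we make no reckoning for them.

The forecast gives 20% for east, 20.5% for north-east, 16.5% for north-west and 17% for north, and it names north-east as best: “Simultaneous charging is my best guess.” Its north-west number stands higher than our 14.7%.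

The flasks give 18.3% for east, 18.1% for north-east, 13.6% for north-west and 20.6% for north, so north is best.

    starting material + free catalyst ⇌ catalyst intermediate A (K = 17.0 M⁻¹, k = 26.0 M⁻¹ s⁻¹)
    reagent + catalyst intermediate A ⇌ free catalyst + target (K = 0.910, k = 41.0 M⁻¹ s⁻¹)
    second substrate + free catalyst ⇌ catalyst intermediate B (K = 16.0 M⁻¹, k = 55.0 M⁻¹ s⁻¹)
    reagent + catalyst intermediate B → free catalyst + second product (k = 46.0 M⁻¹ s⁻¹)
    crystals ⇌ target, rate k5*(cs5 - [target]) while solid is left; crystals form when [target] > cs5 (solubility = 0.310 mM, k = 0.0920 s⁻¹)

North-west lies 1.1 points below the reading at its full-charge time. Its neighbour takes 52 mM of reagent, with the same full-charge time of 10.0 min. First order multiplies north-west's 13.6% by the charge ratio 2.50, which gives 34.0%. The neighbour gives 27.5%, a factor of 2.02, and ends with 68% of its reagent still there.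

(The readings are calculated with constants of no real substance, noise included.)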